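**Retrosynthetic overview**

1. The 6β-(E)-3-hydroxycinnamate is opened last to an acrylate plus 3-iodophenol (Heck), leaving 5α,7αH-eudesmane-4β,6β-diol, whose 6β-OH comes from a 6-ketone by α-face hydride delivery.
2. Key disconnection: C5–C10 and C8–C9 of the decalin are cut in one retro-[4+2] step to an acyclic triene, a 2-silyloxydiene C5=C6(O)–C7(iPr)=C8 tethered through C4–C3–C2–C1 to a Z-vinyl sulfone C9=C10(Me); the sulfonyl group on C9 is a removable activator.
3. Enabling feature: in ring B the oxygen-bearing C6 lies between C5 and C7, so ring B is the adduct of a 2-oxydiene and the C9=C10 alkene, and the ring A chain C4–C3–C2–C1 is the tether. The syn 1,3-dioxygen array O–C4–C5–C6–O lets one silicon atom join the C4 oxygen to the dienol oxygen in a temporary dioxasiline ring, through which C4 controls C5 and C10.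
4. The triene comes from hepta-1,6-diyne: carboalumination/hydroxymethylation, Sharpless epoxidation and hydride opening (sets C4), iodosulfonylation/methyl coupling (Z-vinyl sulfone), then oxidation, Nozaki–Hiyama–Kishi coupling and oxidation (enone).
5. Ring order: temporary dioxasiline ring (step 9), then rings A and B together (step 10); the silicon ring is opened in step 11 and the arene is attached last.

Key step: step 10

Remark: eudesmane numbering is used for the skeleton at every stage (C4 carbinol, C5/C10 ring fusion, C6 ester carbon, C7 isopropyl carbon) and β denotes the face of the C10 methyl group; hepta-1,6-diyne, 2-bromo-3-methylbut-1-ene, acryloyl chloride and 3-iodophenol are taken as purchased.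

**Route**

Step 1
Reactants: 1 hepta-1,6-diyne
Product: 3 (2E)-3-methyloct-2-en-7-yn-1-ol, via alkenylalane 2 (not isolated)
Conditions: AlMe3, Cp2ZrCl2 (cat.), CH2Cl2, 0 °C to rt (1 in threefold excess, recovered by distillation); then (CH2O)n, THF, 0 °C to rt; aq. work-up
Reagents that add atoms: trimethylaluminium C[Al](C)C; formaldehyde (as paraformaldehyde) C=O
Why: Zirconium-catalysed carboalumination (Negishi) should add methyl and aluminium syn across one terminal alkyne with the metal at the terminus, the excess of diyne limiting double addition, and the alkenylalane should be hydroxymethylated by formaldehyde with retention to give the E-trisubstituted allylic alcohol.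

Step 2
Reactants: 3 (2E)-3-methyloct-2-en-7-yn-1-ol
Product: 4 [(2S,3S)-3-methyl-3-(pent-4-yn-1-yl)oxiran-2-yl]methanol
Conditions: Ti(OiPr)4 (cat.), L-(+)-diethyl tartrate (cat.), t-BuOOH, 4 Å MS, CH2Cl2, −20 °C
Reagents that add atoms: tert-butyl hydroperoxide CC(C)(C)OO
Why: Sharpless asymmetric epoxidation of the allylic alcohol, in which the L-(+)-tartrate catalyst delivers oxygen in the same sense as for geraniol to give the (2S,3S)-epoxide, should set the configuration of the future C4 carbinol carbon while the remote alkyne is untouched.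

Step 3
Reactants: 4 [(2S,3S)-3-methyl-3-(pent-4-yn-1-yl)oxiran-2-yl]methanol
Product: 5 (3S)-3-methyloct-7-yne-1,3-diol
Conditions: NaAlH2(OCH2CH2OMe)2 (Red-Al), THF, 0 °C; aq. Rochelle salt
Reagents that add atoms: none
Why: Hydroxyl-directed reductive opening of the 2,3-epoxy alcohol, with intramolecular hydride delivery from the aluminium alkoxide to C2, should give the 1,3-diol, and because the C–O bond at the quaternary carbon is not broken the tertiary carbinol keeps its configuration, now (S).

Step 4
Reactants: 5 (3S)-3-methyloct-7-yne-1,3-diol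
Product: 6 (3S,7E)-7-iodo-3-methyl-8-(phenylsulfonyl)oct-7-ene-1,3-diol
Conditions: PhSO2Na, I2, EtOAc/H2O, rt, visible light
Reagents that add atoms: sodium benzenesulfinate [Na+].[O-]S(=O)c1ccccc1; iodine II
Why: Radical iodosulfonylation of the terminal alkyne, in which the sulfonyl radical adds to the terminal carbon and the vinyl radical abstracts iodine anti to it, should give the (E)-β-iodovinyl sulfone without touching the hydroxyl groups.

Step 5
Reactants: 6 (3S,7E)-7-iodo-3-methyl-8-(phenylsulfonyl)oct-7-ene-1,3-diol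
Product: 7 (3S,7Z)-3,7-dimethyl-8-(phenylsulfonyl)oct-7-ene-1,3-diol
Conditions: MeZnCl (excess), Pd(PPh3)4 (cat.), THF, 0 °C to rt
Reagents that add atoms: methylzinc chloride C[Zn]Cl
Why: Negishi cross-coupling at the vinylic carbon–iodine bond proceeds with retention of alkene geometry, so the methyl group should enter trans to the sulfonyl group and give the Z-trisubstituted vinyl sulfone (the descriptor changes from E to Z only through the priority rules), the hydroxyl groups being present as inert zinc alkoxides.

Step 6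
Reactants: 7 (3S,7Z)-3,7-dimethyl-8-(phenylsulfonyl)oct-7-ene-1,3-diol
Product: 8 (3S,7Z)-3-hydroxy-3,7-dimethyl-8-(phenylsulfonyl)oct-7-enal
Conditions: TEMPO (cat.), PhI(OAc)2, CH2Cl2, rt
Reagents that add atoms: none
Why: The oxoammonium (TEMPO) oxidation is selective for the primary alcohol and should give the β-hydroxy aldehyde, the tertiary alcohol being unoxidisable and the vinyl sulfone inert.

Step 7
Reactants: 8 (3S,7Z)-3-hydroxy-3,7-dimethyl-8-(phenylsulfonyl)oct-7-enal, 9 2-bromo-3-methylbut-1-ene
Product: 11 (5S,9Z)-5,9-dimethyl-10-(phenylsulfonyl)-2-(propan-2-yl)deca-1,9-diene-3,5-diol (both C3 epimers), via alkenylchromium dichloride 10 (not isolated)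
Conditions: CrCl2 (excess), NiCl2 (cat.), DMF, rt
Reagents that add atoms: chromium dichloride [Cr+2].[Cl-].[Cl-] (to intermediate 10 only)
Why: Nozaki–Hiyama–Kishi coupling, in which the alkenylchromium reagent formed from 9 adds only to the aldehyde and tolerates the free tertiary hydroxyl and the vinyl sulfone, should join C6 to C7, and the new carbinol centre may form as a mixture because it is removed in step 8.

Step 8
Reactants: 11 (5S,9Z)-5,9-dimethyl-10-(phenylsulfonyl)-2-(propan-2-yl)deca-1,9-diene-3,5-diol
Product: 12 (5S,9Z)-5-hydroxy-5,9-dimethyl-10-(phenylsulfonyl)-2-(propan-2-yl)deca-1,9-dien-3-one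
Conditions: Dess–Martin periodinane, NaHCO3, CH2Cl2, 0 °C to rt
Reagents that add atoms: none
Why: Dess–Martin oxidation of the secondary allylic alcohol under buffered conditions should give the β-hydroxy enone without dehydration, retro-aldol cleavage or oxa-Michael closure, the tertiary alcohol being unoxidisable.

Step 9
Reactants: 12 (5S,9Z)-5-hydroxy-5,9-dimethyl-10-(phenylsulfonyl)-2-(propan-2-yl)deca-1,9-dien-3-one
Product: 13 (4S)-4-methyl-6-(3-methylbut-1-en-2-yl)-4-[(4Z)-4-methyl-5-(phenylsulfonyl)pent-4-en-1-yl]-2,2-di(propan-2-yl)-4H-1,3,2-dioxasiline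
Conditions: iPr2Si(OTf)2, Et3N, CH2Cl2, −78 to 0 °C
Reagents that add atoms: di(propan-2-yl)silyl bis(trifluoromethanesulfonate) CC(C)[Si](OS(=O)(=O)C(F)(F)F)(OS(=O)(=O)C(F)(F)F)C(C)C
Why: Silyl triflate silylation of the tertiary hydroxyl and amine-mediated soft enolisation toward C5, the only enolisable position, followed by intramolecular O-silylation should close the six-membered dioxasiline (cyclic silylene enol ether formation), whose ring forces the Z enol ether geometry and leaves the 2-silyloxydiene in place.

Step 10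
Reactants: 13 (4S)-4-methyl-6-(3-methylbut-1-en-2-yl)-4-[(4Z)-4-methyl-5-(phenylsulfonyl)pent-4-en-1-yl]-2,2-di(propan-2-yl)-4H-1,3,2-dioxasiline
Product: 14 4β,6-O-[di(propan-2-yl)silanediyl]-9α-(phenylsulfonyl)-5α-eudesm-6-ene-4β,6-diol (trans-fused decalin; C10 methyl β; H5 α; C4 methyl α)
Conditions: PhMe (0.01 M), BHT (cat.), 160 °C, sealed silylated tube
Reagents that add atoms: none
Why: Thermal intramolecular Diels–Alder reaction (type 1, 1,7,9-decatriene class) in which the 2-silyloxydiene C5=C6(OSi)–C7=C8 adds across the Z-vinyl sulfone C9=C10 in a concerted but asynchronous [4+2] event, the nucleophilic diene terminus C5 bonding to the β-carbon C10 of the sulfone ahead of C8–C9; the closest known reactions are thermal intramolecular Diels–Alder cyclisations of sulfonyl-activated decatrienes and of enone-derived 2-silyloxydienes (the pericyclic counterpart of an intramolecular double Michael addition). Ring B is closed by the [4+2] cycloaddition itself (six-membered, boat-like) and ring A by the same C5–C10 bond through the four-carbon tether C4–C3–C2–C1 in the fused mode with a chair-like tether. C5 is controlled by the C4 stereocentre through the dioxasiline ring: the O–C4 bond is held in the diene plane, so the tether can deliver the dienophile only to the diene face that carries C3, which places H5 cis to the C4 methyl group. C10 is controlled by the chair tether, which puts C1 exo and the C10 methyl endo (trans ring fusion), since a cis fusion would need a boat tether and would also force the sulfonyl group endo; the C9 configuration (sulfonyl α, cis to C1) follows from the Z-alkene and is erased in step 13. The step needs facial selectivity and trans fusion (regiochemistry is fixed by the tether and is electronically matched), and both should be secured by the temporary silicon ring (fixed Z enol ether, in-plane C4–O, fully substituted C4 that favours folding) together with the Z-sulfone. The resulting silyl enol ether C6=C7 already carries the C6 oxygen of the target.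

Step 11
Reactants: 14 4β,6-O-[di(propan-2-yl)silanediyl]-9α-(phenylsulfonyl)-5α-eudesm-6-ene-4β,6-diol
Product: 16 4β-hydroxy-9α-(phenylsulfonyl)-5α,7αH-eudesman-6-one, via enol 15 (not isolated)
Conditions: HF·pyridine, pyridine, THF, 0 °C
Reagents that add atoms: none
Why: Fluoride cleavage of both Si–O bonds frees the enol, whose ketonisation by protonation at C7 should place the isopropyl group equatorial (β), the only arrangement without a syn-diaxial clash with the 9α-sulfonyl group, while the buffered medium should spare the β-hydroxy ketone from dehydration and retro-aldol cleavage.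

Step 12
Reactants: 16 4β-hydroxy-9α-(phenylsulfonyl)-5α,7αH-eudesman-6-one
Product: 17 9α-(phenylsulfonyl)-5α,7αH-eudesmane-4β,6β-diol
Conditions: NaBH4, MeOH/CH2Cl2, −40 to 0 °C
Reagents that add atoms: none
Why: Borohydride reduction of the 6-ketone should occur from the α face, because the β face is screened by the axial C10 methyl group and the axial 4β-hydroxyl (as in 6-oxo-5α-steroids), and so give the axial 6β-alcohol.

Step 13
Reactants: 17 9α-(phenylsulfonyl)-5α,7αH-eudesmane-4β,6β-diol
Product: 18 5α,7αH-eudesmane-4β,6β-diol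
Conditions: Na(Hg), Na2HPO4, MeOH/THF, −20 °C to rt
Reagents that add atoms: none
Why: Reductive desulfonylation by sodium amalgam (electron transfer to the aryl sulfone, C–S cleavage and protonation) should turn C9 into a methylene group, the phosphate buffer keeping the diol and the ring system untouched.

Step 14
Reactants: 18 5α,7αH-eudesmane-4β,6β-diol, 19 acryloyl chloride
Product: 20 4β-hydroxy-5α,7αH-eudesman-6β-yl prop-2-enoate
Conditions: Et3N, DMAP (cat.), BHT (trace), CH2Cl2, 0 °C to rt
Reagents that add atoms: none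
Why: DMAP-catalysed acylation with the small and reactive acid chloride should esterify the secondary 6β-hydroxyl, whereas the tertiary 4β-hydroxyl is too hindered to react.

Step 15
Reactants: 20 4β-hydroxy-5α,7αH-eudesman-6β-yl prop-2-enoate, 21 3-iodophenol
Product: 22 4β-hydroxy-5α,7αH-eudesman-6β-yl (2E)-3-(3-hydroxyphenyl)prop-2-enoate (CNP0283603.1)
Conditions: Pd(OAc)2 (cat.), P(o-tol)3, Et3N, MeCN, 80 °C
Reagents that add atoms: none
Why: Mizoroki–Heck arylation of the acrylate with the aryl iodide (syn insertion then syn β-hydride elimination) should give the E-cinnamate, and the free phenol, the tertiary alcohol and the ester are tolerated.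

**Compound list**

1 | hepta-1,6-diyne | C#CCCCC#C | starting material
2 | (E)-dimethyl(2-methylhept-1-en-6-yn-1-yl)alane | C[Al](C)/C=C(\C)CCCC#C | intermediate (not isolated)
3 | (2E)-3-methyloct-2-en-7-yn-1-ol | OC/C=C(\C)CCCC#C | intermediate
4 | [(2S,3S)-3-methyl-3-(pent-4-yn-1-yl)oxiran-2-yl]methanol | OC[C@@H]1O[C@@]1(C)CCCC#C | intermediate
5 | (3S)-3-methyloct-7-yne-1,3-diol | OCC[C@@](C)(O)CCCC#C | intermediate
6 | (3S,7E)-7-iodo-3-methyl-8-(phenylsulfonyl)oct-7-ene-1,3-diol | OCC[C@@](C)(O)CCC/C(I)=C\S(=O)(=O)c1ccccc1 | intermediate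
7 | (3S,7Z)-3,7-dimethyl-8-(phenylsulfonyl)oct-7-ene-1,3-diol | OCC[C@@](C)(O)CCC/C(C)=C\S(=O)(=O)c1ccccc1 | intermediate
8 | (3S,7Z)-3-hydroxy-3,7-dimethyl-8-(phenylsulfonyl)oct-7-enal | O=CC[C@@](C)(O)CCC/C(C)=C\S(=O)(=O)c1ccccc1 | intermediate
9 | 2-bromo-3-methylbut-1-ene | C=C(Br)C(C)C | starting material
10 | dichloro(3-methylbut-1-en-2-yl)chromium (trivalent chromium) | C=C(C(C)C)[Cr](Cl)Cl | intermediate (not isolated)
11 | (5S,9Z)-5,9-dimethyl-10-(phenylsulfonyl)-2-(propan-2-yl)deca-1,9-diene-3,5-diol (both C3 epimers) | C=C(C(C)C)C(O)C[C@@](C)(O)CCC/C(C)=C\S(=O)(=O)c1ccccc1 | intermediate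
12 | (5S,9Z)-5-hydroxy-5,9-dimethyl-10-(phenylsulfonyl)-2-(propan-2-yl)deca-1,9-dien-3-one | C=C(C(C)C)C(=O)C[C@@](C)(O)CCC/C(C)=C\S(=O)(=O)c1ccccc1 | intermediate
13 | (4S)-4-methyl-6-(3-methylbut-1-en-2-yl)-4-[(4Z)-4-methyl-5-(phenylsulfonyl)pent-4-en-1-yl]-2,2-di(propan-2-yl)-4H-1,3,2-dioxasiline | C=C(C(C)C)C1=C[C@](C)(CCC/C(C)=C\S(=O)(=O)c2ccccc2)O[Si](C(C)C)(C(C)C)O1 | intermediate
14 | 4β,6-O-[di(propan-2-yl)silanediyl]-9α-(phenylsulfonyl)-5α-eudesm-6-ene-4β,6-diol | CC(C)C1=C2O[Si](C(C)C)(C(C)C)O[C@@]3(C)CCC[C@@](C)([C@@H]23)[C@H](S(=O)(=O)c4ccccc4)C1 | intermediate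
15 | 9α-(phenylsulfonyl)-5α-eudesm-6-ene-4β,6-diol (free enol) | CC(C)C1=C(O)[C@H]2[C@@](C)(O)CCC[C@]2(C)[C@H](S(=O)(=O)c3ccccc3)C1 | intermediate (not isolated)
16 | 4β-hydroxy-9α-(phenylsulfonyl)-5α,7αH-eudesman-6-one | CC(C)[C@@H]1C[C@@H](S(=O)(=O)c2ccccc2)[C@@]2(C)CCC[C@](C)(O)[C@@H]2C1=O | intermediate
17 | 9α-(phenylsulfonyl)-5α,7αH-eudesmane-4β,6β-diol | CC(C)[C@@H]1C[C@@H](S(=O)(=O)c2ccccc2)[C@@]2(C)CCC[C@](C)(O)[C@@H]2[C@@H]1O | intermediate
18 | 5α,7αH-eudesmane-4β,6β-diol | CC(C)[C@@H]1CC[C@@]2(C)CCC[C@](C)(O)[C@@H]2[C@@H]1O | intermediate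
19 | acryloyl chloride | C=CC(=O)Cl | starting material
20 | 4β-hydroxy-5α,7αH-eudesman-6β-yl prop-2-enoate | CC(C)[C@@H]1CC[C@@]2(C)CCC[C@](C)(O)[C@@H]2[C@@H]1OC(=O)C=C | intermediate
21 | 3-iodophenol | Oc1cccc(I)c1 | starting material
22 | 4β-hydroxy-5α,7αH-eudesman-6β-yl (2E)-3-(3-hydroxyphenyl)prop-2-enoate | CC(C)[C@@H]1CC[C@@]2(C)CCC[C@](C)(O)[C@@H]2[C@@H]1OC(=O)/C=C/c1cccc(O)c1 | target

**Step count and risks**

Total steps: 15. Longest linear sequence: 15 steps (1 to 22; compounds 9, 19 and 21 are purchased).

Steps most likely to fail: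

Step 10. The cycloaddition may be too slow, because the β,β-disubstituted vinyl sulfone has to form the quaternary C10, so that thermal decomposition or hydrolysis of the silyl dienol ether competes; the ring fusion may also form with poor trans selectivity. Fallback (anionic instead of pericyclic ring formation), setting out from 13: MeLi in THF at −20 °C should cleave the enol Si–O bond to give the lithium Z-dienolate with the C4 oxygen still silylated. Intramolecular double Michael addition (C5 to C10, then the α-sulfonyl carbanion C9 to C8) and protonation should give 4β-{[methyldi(propan-2-yl)silyl]oxy}-9-(phenylsulfonyl)-5α,7αH-eudesman-6-one F1 as C9 epimers. HF·pyridine should give 4β-hydroxy-9-(phenylsulfonyl)-5α,7αH-eudesman-6-one F2, NaBH4 should give 9-(phenylsulfonyl)-5α,7αH-eudesmane-4β,6β-diol F3, and Na(Hg)/Na2HPO4 removes the sulfonyl group of both C9 epimers, which returns to the route at 18. Control of C5 by C4 is expected to be less secure in this mode than in the tethered cycloaddition.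

Step 9. Closure of the silicon ring onto the hindered tertiary hydroxyl may remain incomplete, or oxa-Michael cyclisation of the hydroxy enone to a tetrahydropyranone may outrun silylation. Fallback (acyclic stereocontrol without the temporary ring), setting out from 12: Et3SiOTf/Et3N in CH2Cl2 should give triethyl{[(3Z,5S,9Z)-5,9-dimethyl-10-(phenylsulfonyl)-2-(propan-2-yl)-5-[(triethylsilyl)oxy]deca-1,3,9-trien-3-yl]oxy}silane F4. Its thermal intramolecular Diels–Alder reaction would rely on allylic 1,3-strain (the C4 oxygen, the smallest C4 substituent, eclipsing the Z-silyloxy group) and on avoiding a syn-diaxial methyl/methyl contact, and should give 4β,6-bis[(triethylsilyl)oxy]-9α-(phenylsulfonyl)-5α-eudesm-6-ene F5. HF·pyridine returns to the route at 16.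

Step 14. Acylation of the axial 6β-hydroxyl, which is flanked by the isopropyl group and syn-diaxial to the C10 methyl group and the 4β-hydroxyl, may stall, or the acrylate may polymerise under the basic conditions. Fallback (condensation instead of acylation/arylation), setting out from 18: heating with Meldrum's acid in PhMe at 90 °C should give 3-{[4β-hydroxy-5α,7αH-eudesman-6β-yl]oxy}-3-oxopropanoic acid F6. Knoevenagel–Doebner condensation of F6 with 3-hydroxybenzaldehyde (pyridine, piperidine cat., 90 °C) with loss of CO2 should give the E-cinnamate and returns to the route at 22.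

Further compounds
F1 | step 10 | 4β-{[methyldi(propan-2-yl)silyl]oxy}-9-(phenylsulfonyl)-5α,7αH-eudesman-6-one (both C9 epimers) | CC(C)[C@@H]1CC(S(=O)(=O)c2ccccc2)[C@@]2(C)CCC[C@](C)(O[Si](C)(C(C)C)C(C)C)[C@@H]2C1=O
F2 | step 10 | 4β-hydroxy-9-(phenylsulfonyl)-5α,7αH-eudesman-6-one (both C9 epimers) | CC(C)[C@@H]1CC(S(=O)(=O)c2ccccc2)[C@@]2(C)CCC[C@](C)(O)[C@@H]2C1=O
F3 | step 10 | 9-(phenylsulfonyl)-5α,7αH-eudesmane-4β,6β-diol (both C9 epimers) | CC(C)[C@@H]1CC(S(=O)(=O)c2ccccc2)[C@@]2(C)CCC[C@](C)(O)[C@@H]2[C@@H]1O
F4 | step 9 | triethyl{[(3Z,5S,9Z)-5,9-dimethyl-10-(phenylsulfonyl)-2-(propan-2-yl)-5-[(triethylsilyl)oxy]deca-1,3,9-trien-3-yl]oxy}silane | C=C(C(C)C)/C(O[Si](CC)(CC)CC)=C/[C@@](C)(O[Si](CC)(CC)CC)CCC/C(C)=C\S(=O)(=O)c1ccccc1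
F5 | step 9 | 4β,6-bis[(triethylsilyl)oxy]-9α-(phenylsulfonyl)-5α-eudesm-6-ene | CC(C)C1=C(O[Si](CC)(CC)CC)[C@H]2[C@@](C)(O[Si](CC)(CC)CC)CCC[C@]2(C)[C@H](S(=O)(=O)c3ccccc3)C1
F6 | step 14 | 3-{[4β-hydroxy-5α,7αH-eudesman-6β-yl]oxy}-3-oxopropanoic acid | CC(C)[C@@H]1CC[C@@]2(C)CCC[C@](C)(O)[C@@H]2[C@@H]1OC(=O)CC(=O)O
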